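**The set-up.** The enzyme turns substrate into product while added ligand holds it back. I must say how much product each set-up gives, all at 96 µM of ligand.

common to all: enzyme 0.01 mol%

|  | substrate | added ligand | remark | time |
|---|---|---|---|---|
| amber | 0.17 M | 96 µM | run made earlier |  |
| green | 0.17 M | 48 µM | run made earlier |  |
| teal | 0.17 M | 190 µM | run made earlier |  |
| north | 0.17 M (fed, over 40.0 h) | 96 µM | all but substrate at the start; substrate goes in evenly over 40.0 h, the run ends at 40 h | 40 h |
| west | 0.17 M | 96 µM | everything together in a closed stirred flask, run for 40 h | 40 h |
| east | 0.17 M | 96 µM | one stirred flow tank at steady state, fed with the mixture as stated, mean residence time 200 h |  |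
| south-east | 0.17 M | 96 µM | one stirred flow tank at steady state, fed with the mixture as stated, mean residence time 40 h |  |

- amber (time / h: product / %, substrate / %): 3.00: 6, 96; 6.00: 7, 93; 12.0: 16, 81; 20.0: 32, 75; 40.0: 52, 53
- green (time / h: product / %, substrate / %): 8.00: 27, 74; 15.0: 43, 60; 25.0: 63, 40; 30.0: 65, 31; 40.0: 82, 25
- teal (time / h: product / %, substrate / %): 8.00: 5, 97; 15.0: 12, 87; 25.0: 16, 85; 30.0: 18, 80; 40.0: 27, 76

(readings scatter by 2 percentage points)

- order of the set-ups by the amount of product at the outlet or at the end, in percent of the substrate put in, highest first (north / west / east / south-east)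
- amount of product at the outlet or at the end, in percent of the substrate put in, north
- amount of product at the outlet or at the end, in percent of the substrate put in, west
- amount of product at the outlet or at the end, in percent of the substrate put in, east
- amount of product at the outlet or at the end, in percent of the substrate put in, south-east

- the stated concentrations are those of everything mixed, before any reaction; amounts are the same in each set-up
- the feed brings no volume worth counting
- the earlier runs were made in a closed, stirred flask

**The puzzle.** Let k be the fraction of substrate lost per hour, a pseudo-first-order constant, read as ln(1/S)/t from the substrate share S at 40.0 h. Green reads 0.0347 h⁻¹ and teal 0.00686 h⁻¹. From green to teal the ligand rises by a factor of 3.96, yet k falls by a factor of 5.05, more than plain proportion allows.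

**Free ligand.** The charge holds 17.0 µM of enzyme. I take binding as fast and tight, one ligand per enzyme, and reckon with the free ligand L_f, the added ligand minus the enzyme. That is 31.0 µM in green and 173 µM in teal, a factor of 5.58, which lies nearer to the fall in k than 3.96 does. Amber has 79.0 µM and reads 0.0159 h⁻¹. I call k times L_f the brake product Q, and amber gives 1.25 µM h⁻¹, against 1.08 µM h⁻¹ for green and 1.19 µM h⁻¹ for teal.

**My reckoning.** North, west, east and south-east hold amber's 96 µM of ligand and its enzyme loading, so they have amber's L_f, and I take k = Q/L_f. With 0.635 as k times 40 h, I get 47.0% for west, 26.0% for north, 76.0% for east and 38.8% for south-east.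

**The result.** The forecast, which says “The ligand is therefore an inhibitor”, gives east > west > south-east > north with 27%, 50%, 77% and 40% for north, west, east and south-east, each higher than my figure. The flask gives east > west > south-east > north, with 27.3%, 48.4%, 75.9% and 40.9%.

    substrate + enzyme → product + enzyme, rate k1*[substrate]^1.5*[enzyme]/(1 + ([substrate]/Kh1)^1.5) (0.130 M, k = 1.00 × 10⁵ L¹·⁵ mol⁻¹·⁵ h⁻¹)
    enzyme + added ligand ⇌ idle complex, settled at all times (K = 2.20 × 10⁵ L mol⁻¹)

**What happened.** In west, about 5.44% of the enzyme stood free and the rest as idle complex while the turnover step ran for 40 h, and the 51.6% of substrate left gives Q = 1.31 µM h⁻¹. In east, the same step ran at a steady 0.0410 M of substrate, and the 24.1% left gives Q = 1.24 µM h⁻¹. Per mole of substrate, the scheme's step at that east level runs at 1.04 times its pace at the starting 0.17 M.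

The earlier runs and the new flask were computed for an exercise, and the scatter is random.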